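**Plan**

1. Locants: quinone ring C1–C4 (methyl on C2, side chain on C3), chain C1'–C16'. Retrosynthetically the quinone is first masked as its 1,4-dimethoxynaphthalene, then C3–C1' and C4'–C5' are cut in one operation.
2. Enabling feature: C1'–C4' together with the C3' methyl are the five carbons of isoprene, lying between ring carbon C3 and the carbinol carbon C5'. The rest of the chain, C5'–C16', is a C15 aldehyde.
3. Forward: natural phytol is cut down to (3R,7R)-3,7,11-trimethyldodecanal (ozonolysis, desaturation of the methyl ketone, second ozonolysis). Menadione is converted to an arylzinc chloride. Nickel then joins arylzinc, isoprene and aldehyde, and oxidative demethylation finishes the route.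
4. No ring is formed anywhere: the naphthalene nucleus comes from menadione and the chain is joined in a single step.
5. Stereochemistry: C7' and C11' are carried over from phytol. C5' (S) is set by a chiral phosphoramidite on nickel in the key step. The E alkene comes from the syn-allylnickel alkoxide.

Key step: step 8

Assumption: the sense of induction of the phosphoramidite cannot be predicted with confidence. The ligand enantiomer that gives S at C5' would be chosen by a trial with the aldehyde.

**Route**

Step 1
Reactants: 1 natural phytol, (2E,7R,11R)-3,7,11,15-tetramethylhexadec-2-en-1-ol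
Product: 3 (6R,10R)-6,10,14-trimethylpentadecan-2-one, via secondary ozonide 2 (not isolated)
Conditions: O3, CH2Cl2, −78 °C; then PPh3, −78 °C → rt
Reagents that add atoms: ozone, [O-][O+]=O
Why: Ozonolysis with reductive work-up cleaves the only alkene of phytol, releasing C1–C2 as water-soluble glycolaldehyde and leaving the two remote methyl stereocentres untouched.

Step 2
Reactants: 3 (6R,10R)-6,10,14-trimethylpentadecan-2-one
Product: 4 (2Z,6R,10R)-6,10,14-trimethyl-2-(trimethylsilyloxy)pentadec-2-ene
Conditions: TMSCl, Et3N, DMF, 80 °C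
Reagents that add atoms: chlorotrimethylsilane, C[Si](C)(C)Cl
Why: Equilibrating silylation of a methyl alkyl ketone should favour the more substituted enol ether (thermodynamic silyl enol ether formation), placing the enol double bond at C2=C3; the minor terminal isomer is harmless because it has no hydrogen that could be lost in step 3.

Step 3
Reactants: 4 (2Z,6R,10R)-6,10,14-trimethyl-2-(trimethylsilyloxy)pentadec-2-ene
Product: 5 (3E,6R,10R)-6,10,14-trimethylpentadec-3-en-2-one
Conditions: Pd(OAc)2 (10 mol %), O2 (1 atm), DMSO, rt
Reagents that add atoms: none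
Why: Saegusa–Ito oxidation in its aerobic catalytic form: the palladium enolate from 4 loses a β-hydride at C4 to give the E-enone, O2 returns zerovalent palladium to divalent palladium, and the C6 stereocentre is not involved.

Step 4
Reactants: 5 (3E,6R,10R)-6,10,14-trimethylpentadec-3-en-2-one
Product: 7 (3R,7R)-3,7,11-trimethyldodecanal, via secondary ozonide 6 (not isolated)
Conditions: O3, CH2Cl2, −78 °C; then PPh3, −78 °C → rt
Reagents that add atoms: ozone, [O-][O+]=O
Why: Ozonolysis of the enone C3=C4 bond removes C1–C3 as methylglyoxal and leaves the aldehyde, whose nearest stereocentre is β to the carbonyl and therefore cannot epimerise.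

Step 5
Reactants: 8 menadione, 2-methylnaphthalene-1,4-dione
Product: 10 1,4-dimethoxy-2-methylnaphthalene, via 2-methylnaphthalene-1,4-diol 9 (not isolated)
Conditions: Na2S2O4, Bu4NBr (cat.), THF/H2O, rt; then KOH (aq.), Me2SO4, rt
Reagents that add atoms: dimethyl sulfate, COS(=O)(=O)OC
Why: Na2S2O4 reduces the quinone to the hydroquinone, which is O-methylated in the same flask under phase-transfer Williamson conditions before air can reoxidise it (reductive methylation).

Step 6
Reactants: 10 1,4-dimethoxy-2-methylnaphthalene
Product: 11 2-bromo-1,4-dimethoxy-3-methylnaphthalene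
Conditions: Br2, CH2Cl2, 0 °C
Reagents that add atoms: bromine, BrBr
Why: Electrophilic aromatic bromination goes to the only free position of the electron-rich ring, ortho to a methoxy group.

Step 7
Reactants: 11 2-bromo-1,4-dimethoxy-3-methylnaphthalene
Product: 13 (1,4-dimethoxy-3-methylnaphthalen-2-yl)zinc chloride as a THF solution used at once, via aryllithium 12 (not isolated)
Conditions: t-BuLi (2 equiv), THF, −78 °C; then ZnCl2 (THF), −78 → 0 °C
Reagents that add atoms: zinc dichloride, Cl[Zn]Cl
Why: Bromine–lithium exchange followed by transmetalation to zinc gives a weakly basic arylzinc chloride, and the second equivalent of t-BuLi destroys the tert-butyl bromide so that no alkyl halide reaches the nickel catalyst of step 8.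

Step 8
Reactants: 13 (1,4-dimethoxy-3-methylnaphthalen-2-yl)zinc chloride; 14 isoprene; 7 (3R,7R)-3,7,11-trimethyldodecanal
Product: 16 (2E,5S,7R,11R)-1-(1,4-dimethoxy-3-methylnaphthalen-2-yl)-3,7,11,15-tetramethylhexadec-2-en-5-ol, via chlorozinc alkoxide 15 (not isolated)
Conditions: Ni(cod)2 (10 mol %), 1,1'-spirobiindane-7,7'-diyl N,N-dimethylphosphoramidite (12 mol %, the enantiomer that delivers 5S), 14 (4 equiv), 13 (1.5 equiv, added slowly), THF/toluene, sealed vessel, 0 °C → rt; then 1 M HCl (aq.), 0 °C
Reagents that add atoms: none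
Why: Proposed new method: zerovalent nickel carrying one phosphoramidite should bind 14 and the ZnCl2-activated aldehyde 7 and undergo oxidative cyclisation, forming C4'–C5' at the isoprene CH2 next to the methyl-bearing carbon and leaving an η3-allyl alkoxide of divalent nickel; 13 then takes the alkoxide onto zinc and hands its aryl group to nickel, and reductive elimination at the unsubstituted allyl terminus forms C3–C1', regenerates zerovalent nickel and gives alkoxide 15. The closest known reaction type is the nickel-catalysed three-component coupling of organozinc reagents, 1,3-dienes and aldehydes to E-homoallylic alcohols, which has not been shown with an ortho,ortho'-disubstituted arylzinc halide or with ligand-controlled enantioselection. No ring is closed; the step is an intermolecular chain assembly that makes two skeletal bonds. The one new stereocentre, C5' (S), is set in the oxidative cyclisation by the chiral ligand, which must direct the diene terminus to the Re face of the aldehyde because the C7' methyl (C3 of 7) is too remote for useful substrate control. The step needs 1,4-regiochemistry across isoprene, E geometry and chemoselectivity over 1,2-arylation of the aldehyde: the first should follow from the 2-methyl group of isoprene, which steers carbonyl attack to C1 and aryl delivery to the open C4 terminus, the second from the alkoxide tether holding the chain syn on the allyl unit, and the third from the low carbonyl reactivity of an arylzinc chloride compared with a diarylzinc or an aryllithium.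

Step 9
Reactants: 16 (2E,5S,7R,11R)-1-(1,4-dimethoxy-3-methylnaphthalen-2-yl)-3,7,11,15-tetramethylhexadec-2-en-5-ol
Product: 17 2-[(2E,5S,7R,11R)-5-hydroxy-3,7,11,15-tetramethylhexadec-2-en-1-yl]-3-methylnaphthalene-1,4-dione (CNP0289781.1)
Conditions: (NH4)2Ce(NO3)6 (2.2 equiv), MeCN/H2O, 0 °C, short reaction time
Reagents that add atoms: water, O
Why: Oxidative demethylation of the 1,4-dimethoxyarene by the tetravalent cerium salt gives the quinone with both carbonyl oxygens taken from water; the electron-rich arene should be consumed well before the alkene or the secondary alcohol, and any C5' epimer from step 8, a diastereomer, would be removed by chromatography here.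

**Compound list**

1 | natural phytol, (2E,7R,11R)-3,7,11,15-tetramethylhexadec-2-en-1-ol | OC/C=C(\C)CCC[C@H](C)CCC[C@H](C)CCCC(C)C | starting material
2 | secondary ozonide of 1, [5-methyl-5-((4R,8R)-4,8,12-trimethyltridecyl)-1,2,4-trioxolan-3-yl]methanol (ring stereoisomers) | CC1(CCC[C@H](C)CCC[C@H](C)CCCC(C)C)OOC(CO)O1 | intermediate
3 | (6R,10R)-6,10,14-trimethylpentadecan-2-one | CC(=O)CCC[C@H](C)CCC[C@H](C)CCCC(C)C | intermediate
4 | (2Z,6R,10R)-6,10,14-trimethyl-2-(trimethylsilyloxy)pentadec-2-ene (major enol ether) | C/C(O[Si](C)(C)C)=C/CC[C@H](C)CCC[C@H](C)CCCC(C)C | intermediate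
5 | (3E,6R,10R)-6,10,14-trimethylpentadec-3-en-2-one | CC(=O)/C=C/C[C@H](C)CCC[C@H](C)CCCC(C)C | intermediate
6 | secondary ozonide of 5, 1-{5-[(2R,6R)-2,6,10-trimethylundecyl]-1,2,4-trioxolan-3-yl}ethan-1-one (ring stereoisomers) | CC(=O)C1OOC(C[C@H](C)CCC[C@H](C)CCCC(C)C)O1 | intermediate
7 | (3R,7R)-3,7,11-trimethyldodecanal | O=CC[C@H](C)CCC[C@H](C)CCCC(C)C | intermediate
8 | menadione, 2-methylnaphthalene-1,4-dione | CC1=CC(=O)c2ccccc2C1=O | starting material
9 | 2-methylnaphthalene-1,4-diol | Cc1cc(O)c2ccccc2c1O | intermediate
10 | 1,4-dimethoxy-2-methylnaphthalene | COc1cc(C)c(OC)c2ccccc12 | intermediate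
11 | 2-bromo-1,4-dimethoxy-3-methylnaphthalene | COc1c(C)c(Br)c(OC)c2ccccc12 | intermediate
12 | (1,4-dimethoxy-3-methylnaphthalen-2-yl)lithium | COc1c(C)c([Li])c(OC)c2ccccc12 | intermediate
13 | (1,4-dimethoxy-3-methylnaphthalen-2-yl)zinc chloride | COc1c(C)c([Zn]Cl)c(OC)c2ccccc12 | intermediate
14 | isoprene, 2-methylbuta-1,3-diene | C=CC(C)=C | starting material
15 | chlorozinc (2E,5S,7R,11R)-1-(1,4-dimethoxy-3-methylnaphthalen-2-yl)-3,7,11,15-tetramethylhexadec-2-en-5-olate | COc1c(C)c(C/C=C(\C)C[C@@H](O[Zn]Cl)C[C@H](C)CCC[C@H](C)CCCC(C)C)c(OC)c2ccccc12 | intermediate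
16 | (2E,5S,7R,11R)-1-(1,4-dimethoxy-3-methylnaphthalen-2-yl)-3,7,11,15-tetramethylhexadec-2-en-5-ol | COc1c(C)c(C/C=C(\C)C[C@@H](O)C[C@H](C)CCC[C@H](C)CCCC(C)C)c(OC)c2ccccc12 | intermediate
17 | 2-[(2E,5S,7R,11R)-5-hydroxy-3,7,11,15-tetramethylhexadec-2-en-1-yl]-3-methylnaphthalene-1,4-dione | CC1=C(C/C=C(\C)C[C@@H](O)C[C@H](C)CCC[C@H](C)CCCC(C)C)C(=O)c2ccccc2C1=O | target

**Step count and risks**

Total steps: 9. Longest linear sequence: 6 steps (steps 1, 2, 3, 4, 8, 9 from phytol); the menadione branch (steps 5, 6, 7) joins at step 8.

Step 8 (proposed new method, the riskiest). Aryl transfer from the hindered zinc reagent to nickel may be slow, so that isoprene oligomerisation or nickel-mediated 1,2-arylation of the aldehyde takes over, and the ligand may discriminate poorly between the aldehyde faces. The fallback uses known chemistry, sets out from aldehyde 7 (aryl partner from 10) and returns at 16. Aldehyde 7 would be propargylated with allenylboronic acid pinacol ester under a chiral BINOL-derived phosphoric acid (3,3'-bis(2,4,6-triisopropylphenyl) type, antipode chosen for Re-face addition; toluene, 4 Å molecular sieves, −20 °C). This passes through the boronate ester 4,4,5,5-tetramethyl-2-{[(4S,6R,10R)-6,10,14-trimethylpentadec-1-yn-4-yl]oxy}-1,3,2-dioxaborolane F1 and gives, after aqueous work-up, the homopropargylic alcohol (4S,6R,10R)-6,10,14-trimethylpentadec-1-yn-4-ol F2. Silylation (TBSCl, imidazole, DMF) would give the silyl ether tert-butyldimethyl{[(4S,6R,10R)-6,10,14-trimethylpentadec-1-yn-4-yl]oxy}silane F3. Zirconium-catalysed syn-carboalumination (Me3Al, Cp2ZrCl2 cat., CH2Cl2) would introduce the C3' methyl and give the E-alkenylalane {(1E,4S,6R,10R)-4-[(tert-butyldimethylsilyl)oxy]-2,6,10,14-tetramethylpentadec-1-en-1-yl}dimethylalane F4. This would be coupled in the same flask, under Pd(PPh3)4 catalysis, with the benzylic chloride 2-(chloromethyl)-1,4-dimethoxy-3-methylnaphthalene F5, made from 10 with paraformaldehyde and concentrated HCl. The coupling product is the silyl ether tert-butyl{[(2E,5S,7R,11R)-1-(1,4-dimethoxy-3-methylnaphthalen-2-yl)-3,7,11,15-tetramethylhexadec-2-en-5-yl]oxy}dimethylsilane F6, and Bu4NF in THF would free the hydroxyl and rejoin the route at 16.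

Step 3. Palladium may precipitate as metal before it is reoxidised, or the enol ether may lose its silyl group and revert to ketone 3, so that conversion to the enone stalls. The fallback sets out from 4 and returns at 5 by selenoxide elimination instead of palladium chemistry. Treatment of 4 with PhSeCl (THF, −78 °C) should give regiospecifically the selanyl ketone (6R,10R)-6,10,14-trimethyl-3-(phenylselanyl)pentadecan-2-one F7. Oxidation with H2O2 and pyridine in CH2Cl2 (0 °C → rt) would form the selenoxide (6R,10R)-6,10,14-trimethyl-3-(phenylseleninyl)pentadecan-2-one F8, which undergoes syn-elimination toward C4, the only side bearing hydrogen, to give the E-enone 5.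

Step 9. A cerium alkoxide of the homoallylic alcohol may undergo oxidative fragmentation of the C4'–C5' bond, or the hydroxyl may be oxidised, in competition with demethylation. The fallback sets out from 16 and returns at 17 by masking the hydroxyl through the oxidation. Silylation of 16 (TBSCl, imidazole, DMF) would give the silyl ether F6, the same compound as in the fallback to step 8. Oxidation with (NH4)2Ce(NO3)6 in MeCN/H2O at 0 °C would give the quinone silyl ether 2-{(2E,5S,7R,11R)-5-[(tert-butyldimethylsilyl)oxy]-3,7,11,15-tetramethylhexadec-2-en-1-yl}-3-methylnaphthalene-1,4-dione F9. HF·pyridine in THF, which the base-sensitive quinone tolerates, would then remove the silyl group to give 17.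

**Further compounds**

F1 | step 8 | 4,4,5,5-tetramethyl-2-{[(4S,6R,10R)-6,10,14-trimethylpentadec-1-yn-4-yl]oxy}-1,3,2-dioxaborolane | C#CC[C@@H](OB1OC(C)(C)C(C)(C)O1)C[C@H](C)CCC[C@H](C)CCCC(C)C
F2 | step 8 | (4S,6R,10R)-6,10,14-trimethylpentadec-1-yn-4-ol | C#CC[C@@H](O)C[C@H](C)CCC[C@H](C)CCCC(C)C
F3 | step 8 | tert-butyldimethyl{[(4S,6R,10R)-6,10,14-trimethylpentadec-1-yn-4-yl]oxy}silane | C#CC[C@@H](O[Si](C)(C)C(C)(C)C)C[C@H](C)CCC[C@H](C)CCCC(C)C
F4 | step 8 | {(1E,4S,6R,10R)-4-[(tert-butyldimethylsilyl)oxy]-2,6,10,14-tetramethylpentadec-1-en-1-yl}dimethylalane | C[Al](C)/C=C(\C)C[C@@H](O[Si](C)(C)C(C)(C)C)C[C@H](C)CCC[C@H](C)CCCC(C)C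
F5 | step 8 | 2-(chloromethyl)-1,4-dimethoxy-3-methylnaphthalene | COc1c(C)c(CCl)c(OC)c2ccccc12
F6 | step 8 | tert-butyl{[(2E,5S,7R,11R)-1-(1,4-dimethoxy-3-methylnaphthalen-2-yl)-3,7,11,15-tetramethylhexadec-2-en-5-yl]oxy}dimethylsilane | COc1c(C)c(C/C=C(\C)C[C@@H](O[Si](C)(C)C(C)(C)C)C[C@H](C)CCC[C@H](C)CCCC(C)C)c(OC)c2ccccc12
F7 | step 3 | (6R,10R)-6,10,14-trimethyl-3-(phenylselanyl)pentadecan-2-one (C3 epimers) | CC(=O)C([Se]c1ccccc1)CC[C@H](C)CCC[C@H](C)CCCC(C)C
F8 | step 3 | (6R,10R)-6,10,14-trimethyl-3-(phenylseleninyl)pentadecan-2-one (not isolated) | CC(=O)C([Se](=O)c1ccccc1)CC[C@H](C)CCC[C@H](C)CCCC(C)C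
F9 | step 9 | 2-{(2E,5S,7R,11R)-5-[(tert-butyldimethylsilyl)oxy]-3,7,11,15-tetramethylhexadec-2-en-1-yl}-3-methylnaphthalene-1,4-dione | CC1=C(C/C=C(\C)C[C@@H](O[Si](C)(C)C(C)(C)C)C[C@H](C)CCC[C@H](C)CCCC(C)C)C(=O)c2ccccc2C1=O
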